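| flask | solid substrate | coupling partner | remark | time |
|---|---|---|---|---|
| theta | 0.010 M | 4 equiv | run made earlier |  |
| beta | 0.027 M | 4 equiv | run made earlier |  |
| eta | 0.051 M | 4 equiv | run made earlier |  |
| south-west | 0.012 M | 4.00 equiv |  | 20 min |
| north-west | 0.025 M | 4.00 equiv |  | 20 min |
| south | 0.050 M | 4.00 equiv |  | 20 min |

| theta: time / min | theta: target / % | beta: time / min | beta: target / % | eta: time / min | eta: target / % |
|---|---|---|---|---|---|
| 0.833 | 0 | 0.833 | 0 | 0.833 | 2.4 |
| 2.50 | 0.7 | 2.50 | 2.5 | 1.50 | 0.7 |
| 5.00 | 5.7 | 5.00 | 7.1 | 3.00 | 1.3 |
| 8.00 | 12.1 | 8.00 | 14.7 | 5.00 | 5.9 |
| 10.0 | 15.4 | 10.0 | 18.5 | 10.0 | 16.2 |

(each reading ± 1 percentage point)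

- solid, in amounts per volume of the solution: solid substrate
- the numbers in the tables scatter by 1 percentage point (one standard deviation)
- at the start none of the solid substrate is in solution
- a reading or a percentage of target counts all its forms, free or not
- the concentration of target that is asked is that of its free form alone
- "hardly changes" means that all values lie within two and a half points (for a concentration: within two and a half percent of the largest)

- [target] (only what is free in solution) at the end for south-west, north-west, south, in this order
- how that number moves from the first to the last of them (falls all the way / hardly changes / falls, then rises / rises, then falls / rises all the way)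

A leftover is where I begin: the coupling partner, charged at 4.00 equiv, stands in large excess, so I carry its charge C, the equivalents times the loading of solid substrate, which is 0.0480 M in south-west and 0.200 M in south.

I build the flask one process at a time. With the main step alone, the theta, beta and eta runs read 15.4%, 18.5% and 16.2% at 10.0 min, a spread of 3.1 percentage points against a scatter of 1 point, so the percent curves lie close without lying on one another, and I take the eta run, which climbs from 5.9% at 5.00 min to 16.2% at 10.0 min, and extend that slope to 20 min. This straight extension, my own rough estimate, gives 36.8% of the solid substrate as target, which takes 9.20% of the partner's charge. Adding dissolution, which the lag in the readings suggests, makes me hold that estimate loosely, because the runs stop at 10.0 min and do not show how long solid lasts at each loading, and the extension assumes that the slope of the eta run holds on to 20 min. Adding a binding is what moves it, because the question asks for free target while the readings count all its forms. If target sits in a settled one-to-one binding with the coupling partner, with constant K, then bound over free is K times the free partner, roughly K·C, and free target is the total divided by one plus K·C. At fixed equivalents and fixed percent, total and C both grow with the loading, so past the crossing K·C = one, where control passes from the charge to the binding, free target stops following the loading and levels off. The readings count bound and free together and give no K, so I commit to a row that rises and bends, below my rough estimates of total target, 0.00442 M in south-west and 0.0184 M in south.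

The forecast stands at 0.0042 M, 0.0088 M and 0.0175 M, and its row rises all the way: “I take free target as roughly total”.

South-west ends at 0.00104 M of free target, north-west at 0.00184 M and south at 0.00203 M, and the row rises all the way.

    solid substrate ⇌ dissolved substrate, rate k1*(cs1 - [dissolved substrate]) while solid is left; crystals form when [dissolved substrate] > cs1 (solubility = 21.0 mM, k = 0.00239 s⁻¹)
    coupling partner + target ⇌ idle adduct, settled at all times (K = 47.0 L mol⁻¹)
    dissolved substrate + target → side product (k = 0.217 L mol⁻¹ s⁻¹)
    dissolved substrate + coupling partner → target (k = 0.0101 L mol⁻¹ s⁻¹)

With K = 47 L mol⁻¹, binding outweighs release at charge by K·C = 2.26 in south-west, and C carried to south gives 9.40, higher than in south-west. At 20.0 min, with bound forms counted in target and all in percent of the solid substrate charged, south-west holds 17.0% of its 25.8% target as idle adduct, and south holds 31.3% of its 35.4%.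

The numbers in the tables were generated by integration for substances that don't exist, and the scatter is random.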